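**Retrosynthetic overview**
1. Target 39 ⇒ diol-protected longipinenone 32 by two late esterifications (senecioate at C7, then angelate at C9); the enone comes from a tricyclic C3 ketone by Saegusa oxidation, MeLi addition and oxidative 1,3-transposition.
2. Seven-membered ring: C5–C6 bond by intramolecular reductive aldol of an isopropenyl ketone onto a cyclobutanone; the extra C5–OH is removed radically and C7 is set by CBS reduction.
3. Key fragment union: C8–C9 bond by an intermolecular boron aldol between bicyclic aldehyde 16 and 3-methylbut-3-en-2-one 17.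
4. Cyclobutane and six-membered ring together: intramolecular ketene–alkene [2+2] of an (E)-trisubstituted alkenoic acid whose (R)-C3 ether (Brown allylation) controls the face.
5. Ring order: bicyclo[3.1.1]heptanone → seven-membered ring → enone → esters.

Numbering (LN): C11–C1–C2–C3–C4 is the three-carbon bridge with its bridgeheads, C4–C5–C11–C10 the cyclobutane, C5–C6–C7–C8–C9–C10 the four-carbon bridge; "LN-tricycloundecane" is tricyclo[5.4.0.0^2,8]undecane with these locants, and the same labels are used for open-chain precursors.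
Assumption: both Ipc boron reagents are bought as solutions; their facial sense is taken from Brown's allylboration rule and from Paterson's methyl-ketone aldol precedent (the latter recalled with less certainty; the C9 epimer is separable). PMB = 4-methoxybenzyl, TBDPS = tert-butyldiphenylsilyl, TBS = tert-butyldimethylsilyl, TES = triethylsilyl, Ipc = isopinocampheyl, DMP = Dess–Martin periodinane.

**Step 1**
Reactants: 1 prenyl acetate
Product: 2 (2E)-4-hydroxy-3-methylbut-2-en-1-yl acetate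
Conditions: SeO2 (10 mol%), t-BuOOH, salicylic acid (cat.), CH2Cl2, rt
Reagents that add atoms: tert-butyl hydroperoxide, CC(C)(C)OO
Why: SeO2-catalysed allylic oxidation (ene/[2,3] sequence) hydroxylates the (E)-methyl group selectively, which fixes the alkene geometry (C9 trans to C3) needed later.

**Step 2**
Reactants: 2 (2E)-4-hydroxy-3-methylbut-2-en-1-yl acetate
Product: 3 (2E)-4-[(tert-butyldiphenylsilyl)oxy]-3-methylbut-2-en-1-yl acetate
Conditions: t-BuPh2SiCl, imidazole, CH2Cl2, 0 °C → rt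
Reagents that add atoms: tert-butyl(chloro)diphenylsilane, CC(C)(C)[Si](Cl)(c1ccccc1)c1ccccc1
Why: Routine silylation of a primary allylic alcohol that leaves the acetate untouched.

**Step 3**
Reactants: 3 (2E)-4-[(tert-butyldiphenylsilyl)oxy]-3-methylbut-2-en-1-yl acetate
Product: 4 (2E)-4-[(tert-butyldiphenylsilyl)oxy]-3-methylbut-2-en-1-ol
Conditions: K2CO3 (cat.), MeOH, 0 °C
Reagents that add atoms: none
Why: Mild base-catalysed transesterification removes the acetate without touching the silyl ether.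

**Step 4**
Reactants: 4 (2E)-4-[(tert-butyldiphenylsilyl)oxy]-3-methylbut-2-en-1-ol
Product: 5 (2E)-4-[(tert-butyldiphenylsilyl)oxy]-3-methylbut-2-enal
Conditions: MnO2, CH2Cl2, rt
Reagents that add atoms: none
Why: MnO2 oxidation of an allylic alcohol gives the enal chemoselectively and without E/Z isomerisation.

**Step 5**
Reactants: 5 (2E)-4-[(tert-butyldiphenylsilyl)oxy]-3-methylbut-2-enal
Product: 6 (4R,5E)-7-[(tert-butyldiphenylsilyl)oxy]-6-methylhepta-1,5-dien-4-ol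
Conditions: (+)-Ipc2B(allyl) [from (−)-α-pinene], Et2O, −78 °C; then NaOH, H2O2
Reagents that add atoms: (+)-B-allyldiisopinocampheylborane, C=CCB([C@H]1C[C@H]2C[C@@H]([C@@H]1C)C2(C)C)[C@H]1C[C@H]2C[C@@H]([C@@H]1C)C2(C)C
Why: Brown asymmetric allylboration through a chair transition state, in which the (−)-α-pinene-derived reagent adds to the re face of the enal and sets C3 as R.

**Step 6**
Reactants: 6 (4R,5E)-7-[(tert-butyldiphenylsilyl)oxy]-6-methylhepta-1,5-dien-4-ol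
Product: 7 (4R,5E)-7-[(tert-butyldiphenylsilyl)oxy]-4-[(4-methoxybenzyl)oxy]-6-methylhepta-1,5-diene
Conditions: NaH, PMBCl, Bu4NI (cat.), DMF, 0 °C → rt
Reagents that add atoms: 4-methoxybenzyl chloride, COc1ccc(CCl)cc1
Why: Williamson etherification of the secondary alkoxide installs an ether that survives every step up to its oxidative removal.

**Step 7**
Reactants: 7 (4R,5E)-7-[(tert-butyldiphenylsilyl)oxy]-4-[(4-methoxybenzyl)oxy]-6-methylhepta-1,5-diene; 8 methyl acrylate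
Product: 9 methyl (2E,5R,6E)-8-[(tert-butyldiphenylsilyl)oxy]-5-[(4-methoxybenzyl)oxy]-7-methylocta-2,6-dienoate
Conditions: second-generation Grubbs catalyst [RuCl2(H2IMes)(PCy3)(=CHPh)] (5 mol%), CH2Cl2, 40 °C
Reagents that add atoms: none
Why: Olefin cross-metathesis of the terminal alkene with the electron-poor acrylate is E-selective and the trisubstituted alkene does not take part.

**Step 8**
Reactants: 9 methyl (2E,5R,6E)-8-[(tert-butyldiphenylsilyl)oxy]-5-[(4-methoxybenzyl)oxy]-7-methylocta-2,6-dienoate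
Product: 10 methyl (5R,6E)-8-[(tert-butyldiphenylsilyl)oxy]-5-[(4-methoxybenzyl)oxy]-7-methyloct-6-enoate
Conditions: Mg turnings, MeOH, 0 °C → rt
Reagents that add atoms: none
Why: Electron-transfer conjugate reduction by Mg/MeOH saturates only the enoate C=C and leaves the isolated trisubstituted alkene and the ethers alone.

**Step 9**
Reactants: 10 methyl (5R,6E)-8-[(tert-butyldiphenylsilyl)oxy]-5-[(4-methoxybenzyl)oxy]-7-methyloct-6-enoate
Product: 11 (5R,6E)-8-[(tert-butyldiphenylsilyl)oxy]-5-[(4-methoxybenzyl)oxy]-7-methyloct-6-enoic acid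
Conditions: LiOH, THF/MeOH/H2O, rt; then aq. HCl to pH 4
Reagents that add atoms: lithium hydroxide, [Li+].[OH-]
Why: Ester saponification under conditions that the silyl and PMB ethers tolerate.

**Step 10**
Reactants: 11 (5R,6E)-8-[(tert-butyldiphenylsilyl)oxy]-5-[(4-methoxybenzyl)oxy]-7-methyloct-6-enoic acid
Product: 14 (1S,2R,5S,7S)-7-{[(tert-butyldiphenylsilyl)oxy]methyl}-2-[(4-methoxybenzyl)oxy]-7-methylbicyclo[3.1.1]heptan-6-one, via acid chloride 12 (not isolated), via ketene 13 (not isolated)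
Conditions: Me2C=C(Cl)NMe2, CH2Cl2, 0 °C → rt; then slow addition to Et3N, toluene, 110 °C (0.005 M)
Reagents that add atoms: none
Why: Intramolecular thermal ketene–alkene [2+2] cycloaddition in which the ketene carbonyl carbon bonds to the less substituted alkene carbon (bridged bicyclo[3.1.1]heptan-6-one), suprafacial addition to the E-alkene places the C10 methyl syn to the three-carbon bridge, and the (R)-C3 ether directs the face by 1,3-allylic strain (C3–H eclipsing the cis methyl) to set C4 and C11, the minor diastereomer being removed by chromatography.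

**Step 11**
Reactants: 14 (1S,2R,5S,7S)-7-{[(tert-butyldiphenylsilyl)oxy]methyl}-2-[(4-methoxybenzyl)oxy]-7-methylbicyclo[3.1.1]heptan-6-one
Product: 15 (1S,2R,5S,7S)-7-(hydroxymethyl)-2-[(4-methoxybenzyl)oxy]-7-methylbicyclo[3.1.1]heptan-6-one
Conditions: HF·pyridine, pyridine, THF, rt
Reagents that add atoms: none
Why: Fluoride-mediated desilylation frees the primary alcohol while the PMB ether and the cyclobutanone are inert.

**Step 12**
Reactants: 15 (1S,2R,5S,7S)-7-(hydroxymethyl)-2-[(4-methoxybenzyl)oxy]-7-methylbicyclo[3.1.1]heptan-6-one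
Product: 16 (1S,2R,5S,6S)-2-[(4-methoxybenzyl)oxy]-6-methyl-7-oxobicyclo[3.1.1]heptane-6-carbaldehyde
Conditions: DMP, NaHCO3, CH2Cl2, rt
Reagents that add atoms: none
Why: Dess–Martin oxidation gives the non-enolisable neopentyl aldehyde under neutral conditions.

**Step 13 (key fragment union)**
Reactants: 16 (1S,2R,5S,6S)-2-[(4-methoxybenzyl)oxy]-6-methyl-7-oxobicyclo[3.1.1]heptane-6-carbaldehyde; 17 3-methylbut-3-en-2-one
Product: 19 (1S,2R,5S,7S)-7-[(1R)-1-hydroxy-4-methyl-3-oxopent-4-en-1-yl]-2-[(4-methoxybenzyl)oxy]-7-methylbicyclo[3.1.1]heptan-6-one, via boron dienolate 18 (not isolated)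
Conditions: 17, (−)-Ipc2BCl, Et3N, Et2O, 0 °C; then 16, −78 → −20 °C; HN(CH2CH2OH)2 work-up
Reagents that add atoms: none
Why: Intermolecular boron aldol (Paterson type) of the only possible enol borinate of 17, which adds to the aldehyde and not to the hindered cyclobutanone and is steered by the Ipc ligands to the aldehyde re face (C9 = R), with a non-oxidative work-up to avoid Baeyer–Villiger cleavage and chromatographic removal of the minor C9 epimer.

**Step 14**
Reactants: 19 (1S,2R,5S,7S)-7-[(1R)-1-hydroxy-4-methyl-3-oxopent-4-en-1-yl]-2-[(4-methoxybenzyl)oxy]-7-methylbicyclo[3.1.1]heptan-6-one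
Product: 20 (1S,2R,5S,7S)-7-[(1R)-1-[(tert-butyldimethylsilyl)oxy]-4-methyl-3-oxopent-4-en-1-yl]-2-[(4-methoxybenzyl)oxy]-7-methylbicyclo[3.1.1]heptan-6-one
Conditions: t-BuMe2SiOTf, 2,6-lutidine, CH2Cl2, −78 °C
Reagents that add atoms: tert-butyldimethylsilyl triflate, CC(C)(C)[Si](C)(C)OS(=O)(=O)C(F)(F)F
Why: Silyl triflate silylation protects the hindered β-hydroxyl at low temperature before oxa-Michael addition or retro-aldol can occur.

**Step 15**
Reactants: 20 (1S,2R,5S,7S)-7-[(1R)-1-[(tert-butyldimethylsilyl)oxy]-4-methyl-3-oxopent-4-en-1-yl]-2-[(4-methoxybenzyl)oxy]-7-methylbicyclo[3.1.1]heptan-6-one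
Product: 22 (3R,4S,5S,9R,10S,11S)-9-[(tert-butyldimethylsilyl)oxy]-5-hydroxy-3-[(4-methoxybenzyl)oxy]-6,6,10-trimethyl-LN-tricycloundecan-7-one, via copper enolate 21 (not isolated)
Conditions: [(Ph3P)CuH]6, toluene, −40 → 0 °C; aq. NH4Cl
Reagents that add atoms: none
Why: Reductive aldol cyclisation in which copper hydride conjugate reduction forms the tetrasubstituted C6 enolate regiospecifically and this adds to the strained cyclobutanone, the tether from C10 reaching C5 only from the face anti to the three-carbon bridge so that the C5 configuration of the tricycle is fixed.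

**Step 16**
Reactants: 22 (3R,4S,5S,9R,10S,11S)-9-[(tert-butyldimethylsilyl)oxy]-5-hydroxy-3-[(4-methoxybenzyl)oxy]-6,6,10-trimethyl-LN-tricycloundecan-7-one
Product: 23 (3R,4S,5S,7R,9R,10S,11S)-9-[(tert-butyldimethylsilyl)oxy]-3-[(4-methoxybenzyl)oxy]-6,6,10-trimethyl-LN-tricycloundecane-5,7-diol
Conditions: (S)-2-methyl-CBS-oxazaborolidine (0.5 equiv), BH3·SMe2, THF, −20 °C; MeOH
Reagents that add atoms: none
Why: Corey–Bakshi–Shibata reduction in which the (S)-catalyst distinguishes the quaternary C6 side (large) from the C8 methylene (small) and gives the 7R alcohol, trans to the C9 oxygen, under reagent control.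

**Step 17**
Reactants: 23 (3R,4S,5S,7R,9R,10S,11S)-9-[(tert-butyldimethylsilyl)oxy]-3-[(4-methoxybenzyl)oxy]-6,6,10-trimethyl-LN-tricycloundecane-5,7-diol
Product: 24 (3R,4S,5S,7R,9R,10S,11S)-9-[(tert-butyldimethylsilyl)oxy]-3-[(4-methoxybenzyl)oxy]-6,6,10-trimethyl-7-[(triethylsilyl)oxy]-LN-tricycloundecan-5-ol
Conditions: Et3SiOTf (1.1 equiv), 2,6-lutidine, CH2Cl2, −78 °C
Reagents that add atoms: triethylsilyl triflate, CC[Si](CC)(CC)OS(=O)(=O)C(F)(F)F
Why: Selective silylation of the secondary alcohol, because the tertiary cyclobutanol flanked by three fully substituted carbons does not react at −78 °C.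

**Step 18**
Reactants: 24 (3R,4S,5S,7R,9R,10S,11S)-9-[(tert-butyldimethylsilyl)oxy]-3-[(4-methoxybenzyl)oxy]-6,6,10-trimethyl-7-[(triethylsilyl)oxy]-LN-tricycloundecan-5-ol
Product: 25 O-[C5] S-methyl xanthate of 24 with unchanged stereodescriptors (3R,4S,5S,7R,9R,10S,11S)
Conditions: KH, THF, 0 °C; CS2; then MeI
Reagents that add atoms: carbon disulfide, S=C=S; iodomethane, CI
Why: Xanthate formation from the tertiary alkoxide gives a derivative that is stable here because Chugaev syn-elimination would need a bridgehead double bond.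

**Step 19**
Reactants: 25 O-[C5] S-methyl xanthate of 24
Product: 26 (3R,4S,5R,7R,9R,10S,11R)-9-[(tert-butyldimethylsilyl)oxy]-3-[(4-methoxybenzyl)oxy]-6,6,10-trimethyl-7-[(triethylsilyl)oxy]-LN-tricycloundecane
Conditions: Bu3SnH, AIBN (cat.), toluene, 110 °C
Reagents that add atoms: none
Why: Barton–McCombie radical deoxygenation in which the tertiary cyclobutyl radical at C5 takes hydrogen on the only face the tricycle allows, giving the C5–H configuration of the target.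

**Step 20**
Reactants: 26 (3R,4S,5R,7R,9R,10S,11R)-9-[(tert-butyldimethylsilyl)oxy]-3-[(4-methoxybenzyl)oxy]-6,6,10-trimethyl-7-[(triethylsilyl)oxy]-LN-tricycloundecane
Product: 27 (3R,4S,5R,7R,9R,10S,11R)-9-[(tert-butyldimethylsilyl)oxy]-6,6,10-trimethyl-7-[(triethylsilyl)oxy]-LN-tricycloundecan-3-ol
Conditions: DDQ, CH2Cl2/pH 7 buffer, 0 °C
Reagents that add atoms: none
Why: Oxidative PMB cleavage by DDQ is orthogonal to both silyl ethers.

**Step 21**
Reactants: 27 (3R,4S,5R,7R,9R,10S,11R)-9-[(tert-butyldimethylsilyl)oxy]-6,6,10-trimethyl-7-[(triethylsilyl)oxy]-LN-tricycloundecan-3-ol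
Product: 28 (4S,5R,7R,9R,10S,11R)-9-[(tert-butyldimethylsilyl)oxy]-6,6,10-trimethyl-7-[(triethylsilyl)oxy]-LN-tricycloundecan-3-one
Conditions: DMP, NaHCO3, CH2Cl2, rt
Reagents that add atoms: none
Why: Dess–Martin oxidation of the secondary alcohol to the ketone under buffered conditions.

**Step 22**
Reactants: 28 (4S,5R,7R,9R,10S,11R)-9-[(tert-butyldimethylsilyl)oxy]-6,6,10-trimethyl-7-[(triethylsilyl)oxy]-LN-tricycloundecan-3-one
Product: 30 (4S,5R,7R,9R,10S,11R)-9-[(tert-butyldimethylsilyl)oxy]-6,6,10-trimethyl-7-[(triethylsilyl)oxy]-LN-tricycloundec-1-en-3-one, via trimethylsilyl enol ether 29 (not isolated)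
Conditions: LiN(SiMe3)2, Me3SiCl, THF, −78 °C; then Pd(OAc)2, MeCN, rt
Reagents that add atoms: none
Why: Saegusa–Ito oxidation, regiochemically unambiguous because the ketone can enolise only toward C2 (C4 is a bridgehead).

**Step 23**
Reactants: 30 (4S,5R,7R,9R,10S,11R)-9-[(tert-butyldimethylsilyl)oxy]-6,6,10-trimethyl-7-[(triethylsilyl)oxy]-LN-tricycloundec-1-en-3-one
Product: 31 (3S,4S,5R,7R,9R,10S,11R)-9-[(tert-butyldimethylsilyl)oxy]-7-[(triethylsilyl)oxy]longipin-1-en-3-ol (mainly this C3 epimer)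
Conditions: MeLi, THF, −78 °C; aq. NH4Cl
Reagents that add atoms: methyllithium, [Li]C
Why: 1,2-Addition of methyllithium to the enone from the face of the C5 bridge, away from the syn methyl on C10, the configuration of the new carbinol being lost in the next step.

**Step 24**
Reactants: 31 (3S,4S,5R,7R,9R,10S,11R)-9-[(tert-butyldimethylsilyl)oxy]-7-[(triethylsilyl)oxy]longipin-1-en-3-ol
Product: 32 (4R,5S,7R,9R,10R,11R)-9-[(tert-butyldimethylsilyl)oxy]-7-[(triethylsilyl)oxy]longipin-2-en-1-one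
Conditions: pyridinium chlorochromate [C5H5NH][CrO3Cl], 4 Å molecular sieves, CH2Cl2, rt
Reagents that add atoms: none
Why: Dauben–Babler oxidative 1,3-transposition, in which the chromate ester of the tertiary allylic alcohol undergoes a [3,3] shift and oxidation to the β-methyl enone, as precedented for apoverbenone adducts.

**Step 25**
Reactants: 32 (4R,5S,7R,9R,10R,11R)-9-[(tert-butyldimethylsilyl)oxy]-7-[(triethylsilyl)oxy]longipin-2-en-1-one
Product: 33 (4R,5S,7R,9R,10R,11R)-9-[(tert-butyldimethylsilyl)oxy]-7-hydroxylongipin-2-en-1-one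
Conditions: HF·pyridine, pyridine, THF, 0 °C
Reagents that add atoms: none
Why: Selective desilylation, the triethylsilyl ether being cleaved much faster than the hindered tert-butyldimethylsilyl ether.

**Step 26**
Reactants: 33 (4R,5S,7R,9R,10R,11R)-9-[(tert-butyldimethylsilyl)oxy]-7-hydroxylongipin-2-en-1-one; 34 3-methylbut-2-enoyl chloride
Product: 35 (4R,5S,7R,9R,10R,11R)-9-[(tert-butyldimethylsilyl)oxy]-7-[(3-methylbut-2-enoyl)oxy]longipin-2-en-1-one
Conditions: pyridine, DMAP (cat.), CH2Cl2, 0 °C → rt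
Reagents that add atoms: none
Why: DMAP-catalysed acylation with the acid chloride, using pyridine rather than a stronger amine to avoid deconjugation through the vinylketene.

**Step 27**
Reactants: 35 (4R,5S,7R,9R,10R,11R)-9-[(tert-butyldimethylsilyl)oxy]-7-[(3-methylbut-2-enoyl)oxy]longipin-2-en-1-one
Product: 36 (4R,5S,7R,9R,10R,11R)-9-hydroxy-7-[(3-methylbut-2-enoyl)oxy]longipin-2-en-1-one
Conditions: HF·pyridine, THF, rt
Reagents that add atoms: none
Why: Fluoride desilylation under mildly acidic conditions, which do not promote acyl migration or harm the enone.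

**Step 28**
Reactants: 36 (4R,5S,7R,9R,10R,11R)-9-hydroxy-7-[(3-methylbut-2-enoyl)oxy]longipin-2-en-1-one; 37 angelic acid
Product: 39 (4R,5S,7R,9R,10R,11R)-9-{[(2Z)-2-methylbut-2-enoyl]oxy}-7-[(3-methylbut-2-enoyl)oxy]longipin-2-en-1-one (target), via mixed anhydride 38 (not isolated)
Conditions: 37, 2,4,6-trichlorobenzoyl chloride, Et3N, toluene, rt; then 36, 80 °C
Reagents that add atoms: none
Why: Yamaguchi-type esterification through the mixed 2,4,6-trichlorobenzoic anhydride, which acylates hindered secondary alcohols with angelic acid without Z-to-E isomerisation to the tiglate.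

**Compound list**
1 | prenyl acetate (3-methylbut-2-en-1-yl acetate) | CC(C)=CCOC(C)=O | starting material
2 | (2E)-4-hydroxy-3-methylbut-2-en-1-yl acetate | CC(=O)OC/C=C(\C)CO | intermediate
3 | (2E)-4-[(tert-butyldiphenylsilyl)oxy]-3-methylbut-2-en-1-yl acetate | CC(=O)OC/C=C(\C)CO[Si](c1ccccc1)(c1ccccc1)C(C)(C)C | intermediate
4 | (2E)-4-[(tert-butyldiphenylsilyl)oxy]-3-methylbut-2-en-1-ol | OC/C=C(\C)CO[Si](c1ccccc1)(c1ccccc1)C(C)(C)C | intermediate
5 | (2E)-4-[(tert-butyldiphenylsilyl)oxy]-3-methylbut-2-enal | O=C/C=C(\C)CO[Si](c1ccccc1)(c1ccccc1)C(C)(C)C | intermediate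
6 | (4R,5E)-7-[(tert-butyldiphenylsilyl)oxy]-6-methylhepta-1,5-dien-4-ol | C=CC[C@@H](O)/C=C(\C)CO[Si](c1ccccc1)(c1ccccc1)C(C)(C)C | intermediate
7 | (4R,5E)-7-[(tert-butyldiphenylsilyl)oxy]-4-[(4-methoxybenzyl)oxy]-6-methylhepta-1,5-diene | C=CC[C@@H](OCc1ccc(OC)cc1)/C=C(\C)CO[Si](c1ccccc1)(c1ccccc1)C(C)(C)C | intermediate
8 | methyl acrylate | C=CC(=O)OC | starting material
9 | methyl (2E,5R,6E)-8-[(tert-butyldiphenylsilyl)oxy]-5-[(4-methoxybenzyl)oxy]-7-methylocta-2,6-dienoate | COC(=O)/C=C/C[C@@H](OCc1ccc(OC)cc1)/C=C(\C)CO[Si](c1ccccc1)(c1ccccc1)C(C)(C)C | intermediate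
10 | methyl (5R,6E)-8-[(tert-butyldiphenylsilyl)oxy]-5-[(4-methoxybenzyl)oxy]-7-methyloct-6-enoate | COC(=O)CCC[C@@H](OCc1ccc(OC)cc1)/C=C(\C)CO[Si](c1ccccc1)(c1ccccc1)C(C)(C)C | intermediate
11 | (5R,6E)-8-[(tert-butyldiphenylsilyl)oxy]-5-[(4-methoxybenzyl)oxy]-7-methyloct-6-enoic acid | OC(=O)CCC[C@@H](OCc1ccc(OC)cc1)/C=C(\C)CO[Si](c1ccccc1)(c1ccccc1)C(C)(C)C | intermediate
12 | acid chloride of 11 | ClC(=O)CCC[C@@H](OCc1ccc(OC)cc1)/C=C(\C)CO[Si](c1ccccc1)(c1ccccc1)C(C)(C)C | intermediate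
13 | ketene (5R,6E)-8-[(tert-butyldiphenylsilyl)oxy]-5-[(4-methoxybenzyl)oxy]-7-methylocta-1,6-dien-1-one | O=C=CCC[C@@H](OCc1ccc(OC)cc1)/C=C(\C)CO[Si](c1ccccc1)(c1ccccc1)C(C)(C)C | intermediate
14 | (1S,2R,5S,7S)-7-{[(tert-butyldiphenylsilyl)oxy]methyl}-2-[(4-methoxybenzyl)oxy]-7-methylbicyclo[3.1.1]heptan-6-one (7-methyl syn to the C2–C4 bridge) | O=C1[C@H]2CC[C@@H](OCc3ccc(OC)cc3)[C@@H]1[C@@]2(C)CO[Si](c3ccccc3)(c3ccccc3)C(C)(C)C | intermediate
15 | (1S,2R,5S,7S)-7-(hydroxymethyl)-2-[(4-methoxybenzyl)oxy]-7-methylbicyclo[3.1.1]heptan-6-one | O=C1[C@H]2CC[C@@H](OCc3ccc(OC)cc3)[C@@H]1[C@@]2(C)CO | intermediate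
16 | (1S,2R,5S,6S)-2-[(4-methoxybenzyl)oxy]-6-methyl-7-oxobicyclo[3.1.1]heptane-6-carbaldehyde | O=C1[C@H]2CC[C@@H](OCc3ccc(OC)cc3)[C@@H]1[C@@]2(C)C=O | intermediate
17 | 3-methylbut-3-en-2-one | CC(=O)C(C)=C | starting material
18 | diisopinocampheylboron dienolate of 17 | C=C(C)C(=C)OB([C@@H]1C[C@@H]2C[C@H]([C@H]1C)C2(C)C)[C@@H]1C[C@@H]2C[C@H]([C@H]1C)C2(C)C | intermediate
19 | (1S,2R,5S,7S)-7-[(1R)-1-hydroxy-4-methyl-3-oxopent-4-en-1-yl]-2-[(4-methoxybenzyl)oxy]-7-methylbicyclo[3.1.1]heptan-6-one | O=C1[C@H]2CC[C@@H](OCc3ccc(OC)cc3)[C@@H]1[C@@]2(C)[C@H](O)CC(=O)C(C)=C | intermediate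
20 | (1S,2R,5S,7S)-7-[(1R)-1-[(tert-butyldimethylsilyl)oxy]-4-methyl-3-oxopent-4-en-1-yl]-2-[(4-methoxybenzyl)oxy]-7-methylbicyclo[3.1.1]heptan-6-one | O=C1[C@H]2CC[C@@H](OCc3ccc(OC)cc3)[C@@H]1[C@@]2(C)[C@H](O[Si](C)(C)C(C)(C)C)CC(=O)C(C)=C | intermediate
21 | copper enolate from 20 (Ph3P-ligated Cu–O enolate, C6=C7) | O=C1[C@H]2CC[C@@H](OCc3ccc(OC)cc3)[C@@H]1[C@@]2(C)[C@H](O[Si](C)(C)C(C)(C)C)CC(O[Cu])=C(C)C | intermediate
22 | (3R,4S,5S,9R,10S,11S)-9-[(tert-butyldimethylsilyl)oxy]-5-hydroxy-3-[(4-methoxybenzyl)oxy]-6,6,10-trimethyl-LN-tricycloundecan-7-one | CC(C)(C)[Si](C)(C)O[C@@H]1CC(=O)C(C)(C)[C@]2(O)[C@H]3CC[C@@H](OCc4ccc(OC)cc4)[C@@H]2[C@]31C | intermediate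
23 | (3R,4S,5S,7R,9R,10S,11S)-9-[(tert-butyldimethylsilyl)oxy]-3-[(4-methoxybenzyl)oxy]-6,6,10-trimethyl-LN-tricycloundecane-5,7-diol | CC(C)(C)[Si](C)(C)O[C@@H]1C[C@@H](O)C(C)(C)[C@]2(O)[C@H]3CC[C@@H](OCc4ccc(OC)cc4)[C@@H]2[C@]31C | intermediate
24 | (3R,4S,5S,7R,9R,10S,11S)-9-[(tert-butyldimethylsilyl)oxy]-3-[(4-methoxybenzyl)oxy]-6,6,10-trimethyl-7-[(triethylsilyl)oxy]-LN-tricycloundecan-5-ol | CC(C)(C)[Si](C)(C)O[C@@H]1C[C@@H](O[Si](CC)(CC)CC)C(C)(C)[C@]2(O)[C@H]3CC[C@@H](OCc4ccc(OC)cc4)[C@@H]2[C@]31C | intermediate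
25 | O-[C5] S-methyl xanthate of 24 (3R,4S,5S,7R,9R,10S,11S) | CC(C)(C)[Si](C)(C)O[C@@H]1C[C@@H](O[Si](CC)(CC)CC)C(C)(C)[C@]2(OC(=S)SC)[C@H]3CC[C@@H](OCc4ccc(OC)cc4)[C@@H]2[C@]31C | intermediate
26 | (3R,4S,5R,7R,9R,10S,11R)-9-[(tert-butyldimethylsilyl)oxy]-3-[(4-methoxybenzyl)oxy]-6,6,10-trimethyl-7-[(triethylsilyl)oxy]-LN-tricycloundecane | CC(C)(C)[Si](C)(C)O[C@@H]1C[C@@H](O[Si](CC)(CC)CC)C(C)(C)[C@@H]2[C@H]3CC[C@@H](OCc4ccc(OC)cc4)[C@@H]2[C@]31C | intermediate
27 | (3R,4S,5R,7R,9R,10S,11R)-9-[(tert-butyldimethylsilyl)oxy]-6,6,10-trimethyl-7-[(triethylsilyl)oxy]-LN-tricycloundecan-3-ol | CC(C)(C)[Si](C)(C)O[C@@H]1C[C@@H](O[Si](CC)(CC)CC)C(C)(C)[C@@H]2[C@H]3CC[C@@H](O)[C@@H]2[C@]31C | intermediate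
28 | (4S,5R,7R,9R,10S,11R)-9-[(tert-butyldimethylsilyl)oxy]-6,6,10-trimethyl-7-[(triethylsilyl)oxy]-LN-tricycloundecan-3-one | CC(C)(C)[Si](C)(C)O[C@@H]1C[C@@H](O[Si](CC)(CC)CC)C(C)(C)[C@@H]2[C@H]3CCC(=O)[C@@H]2[C@]31C | intermediate
29 | trimethylsilyl enol ether of 28 (C2=C3–OSiMe3) | CC(C)(C)[Si](C)(C)O[C@@H]1C[C@@H](O[Si](CC)(CC)CC)C(C)(C)[C@@H]2[C@H]3CC=C(O[Si](C)(C)C)[C@@H]2[C@]31C | intermediate
30 | (4S,5R,7R,9R,10S,11R)-9-[(tert-butyldimethylsilyl)oxy]-6,6,10-trimethyl-7-[(triethylsilyl)oxy]-LN-tricycloundec-1-en-3-one | CC(C)(C)[Si](C)(C)O[C@@H]1C[C@@H](O[Si](CC)(CC)CC)C(C)(C)[C@@H]2[C@H]3C=CC(=O)[C@@H]2[C@]31C | intermediate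
31 | (3S,4S,5R,7R,9R,10S,11R)-9-[(tert-butyldimethylsilyl)oxy]-7-[(triethylsilyl)oxy]longipin-1-en-3-ol | CC(C)(C)[Si](C)(C)O[C@@H]1C[C@@H](O[Si](CC)(CC)CC)C(C)(C)[C@@H]2[C@H]3C=C[C@](C)(O)[C@@H]2[C@]31C | intermediate
32 | (4R,5S,7R,9R,10R,11R)-9-[(tert-butyldimethylsilyl)oxy]-7-[(triethylsilyl)oxy]longipin-2-en-1-one | CC(C)(C)[Si](C)(C)O[C@@H]1C[C@@H](O[Si](CC)(CC)CC)C(C)(C)[C@@H]2[C@H]3C(=O)C=C(C)[C@@H]2[C@]31C | intermediate
33 | (4R,5S,7R,9R,10R,11R)-9-[(tert-butyldimethylsilyl)oxy]-7-hydroxylongipin-2-en-1-one | CC(C)(C)[Si](C)(C)O[C@@H]1C[C@@H](O)C(C)(C)[C@@H]2[C@H]3C(=O)C=C(C)[C@@H]2[C@]31C | intermediate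
34 | 3-methylbut-2-enoyl chloride (senecioyl chloride) | CC(C)=CC(Cl)=O | starting material
35 | (4R,5S,7R,9R,10R,11R)-9-[(tert-butyldimethylsilyl)oxy]-7-[(3-methylbut-2-enoyl)oxy]longipin-2-en-1-one | CC(C)(C)[Si](C)(C)O[C@@H]1C[C@@H](OC(=O)C=C(C)C)C(C)(C)[C@@H]2[C@H]3C(=O)C=C(C)[C@@H]2[C@]31C | intermediate
36 | (4R,5S,7R,9R,10R,11R)-9-hydroxy-7-[(3-methylbut-2-enoyl)oxy]longipin-2-en-1-one | O[C@@H]1C[C@@H](OC(=O)C=C(C)C)C(C)(C)[C@@H]2[C@H]3C(=O)C=C(C)[C@@H]2[C@]31C | intermediate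
37 | angelic acid [(2Z)-2-methylbut-2-enoic acid] | C/C=C(/C)C(=O)O | starting material
38 | angelic 2,4,6-trichlorobenzoic anhydride | C/C=C(/C)C(=O)OC(=O)c1c(Cl)cc(Cl)cc1Cl | intermediate
39 | (4R,5S,7R,9R,10R,11R)-9-{[(2Z)-2-methylbut-2-enoyl]oxy}-7-[(3-methylbut-2-enoyl)oxy]longipin-2-en-1-one | C/C=C(/C)C(=O)O[C@@H]1C[C@@H](OC(=O)C=C(C)C)C(C)(C)[C@@H]2[C@H]3C(=O)C=C(C)[C@@H]2[C@]31C | target

**Totals and risks**
Total step count: 28. Longest linear sequence: 28 steps (1 → 39).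

Most likely to fail, step 10 (ketene [2+2]): the alkene carries two allylic oxygens and alkylketenes can dimerise, and the facial selectivity rests on the allylic-strain argument. Fallback, keteniminium cycloaddition: acid 11 is coupled with pyrrolidine (EDC·HCl, HOBt) to the pyrrolidine amide F1; Tf2O and 2,4,6-collidine in ClCH2CH2Cl at 80 °C generate the keteniminium ion, which closes to the cyclobutaniminium triflate F2; aqueous NaHCO3 hydrolysis returns ketone 14.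

Second, step 15 (reductive aldol): a seven-membered ring is closed by a tetrasubstituted enolate onto a hindered ketone. Fallback, stepwise enolate generation and SmI2 Reformatsky closure: from enone 20, RhCl(PPh3)3/Et3SiH 1,4-hydrosilylation gives the triethylsilyl enol ether F3, NBS at −78 °C gives the tertiary α-bromo ketone F4, and SmI2 in THF at −78 °C forms the samarium enolate, which closes onto the cyclobutanone to give 22.

Third, step 19 (radical deoxygenation of the very hindered tertiary cyclobutanol, including the xanthate formation that feeds it). Fallback, two-electron C–O cleavage: from alcohol 24, n-BuLi then ClP(O)(NMe2)2 gives the phosphorodiamidate F5; Li in EtNH2/THF/t-BuOH at 0 °C cleaves the C5–O bond and the PMB ether in the same operation and returns to alcohol 27, so that step 20 is not needed.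

**Further compounds**
F1 | step 10 | 1-{(5R,6E)-8-[(tert-butyldiphenylsilyl)oxy]-5-[(4-methoxybenzyl)oxy]-7-methyloct-6-enoyl}pyrrolidine | O=C(CCC[C@@H](OCc1ccc(OC)cc1)/C=C(\C)CO[Si](c1ccccc1)(c1ccccc1)C(C)(C)C)N1CCCC1
F2 | step 10 | pyrrolidinium iminium triflate corresponding to ketone 14 (C=N+ in place of C=O) | [O-]S(=O)(=O)C(F)(F)F.C1CC[N+](C1)=C1[C@H]2CC[C@@H](OCc3ccc(OC)cc3)[C@@H]1[C@@]2(C)CO[Si](c3ccccc3)(c3ccccc3)C(C)(C)C
F3 | step 15 | (1S,2R,5S,7S)-7-[(1R)-1-[(tert-butyldimethylsilyl)oxy]-4-methyl-3-[(triethylsilyl)oxy]pent-3-en-1-yl]-2-[(4-methoxybenzyl)oxy]-7-methylbicyclo[3.1.1]heptan-6-one | O=C1[C@H]2CC[C@@H](OCc3ccc(OC)cc3)[C@@H]1[C@@]2(C)[C@H](O[Si](C)(C)C(C)(C)C)CC(O[Si](CC)(CC)CC)=C(C)C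
F4 | step 15 | (1S,2R,5S,7S)-7-[(1R)-4-bromo-1-[(tert-butyldimethylsilyl)oxy]-4-methyl-3-oxopentyl]-2-[(4-methoxybenzyl)oxy]-7-methylbicyclo[3.1.1]heptan-6-one | O=C1[C@H]2CC[C@@H](OCc3ccc(OC)cc3)[C@@H]1[C@@]2(C)[C@H](O[Si](C)(C)C(C)(C)C)CC(=O)C(C)(C)Br
F5 | step 19 | C5 N,N,N',N'-tetramethylphosphorodiamidate of 24 | CC(C)(C)[Si](C)(C)O[C@@H]1C[C@@H](O[Si](CC)(CC)CC)C(C)(C)[C@]2(OP(=O)(N(C)C)N(C)C)[C@H]3CC[C@@H](OCc4ccc(OC)cc4)[C@@H]2[C@]31C
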